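Atoms are numbered as in the indene core: ring A (cyclopentene) holds C1 to C3, ring B (cyclohexene) holds C4 to C7, and C3a and C7a are the fusion atoms. Ring B is cut at C3a–C4 and at the bond between the two quaternary carbons C6 and C7. Two features are exploited: C3a lies β to C1, which can be a ketone, and the C7 acid lies γ,δ to the C4=C5 alkene. In one flask an isopropenyl copper reagent adds to a cyclopentenone that carries an allylic ester; the silyl enol ether formed masks the ketone, the ester is enolised and an Ireland–Claisen rearrangement forges C6–C7 with chirality transfer. The precursor, ester 15, contains ring A only. Metathesis closes ring B last.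

Key step: step 9

Step 1
Reactants: 1 (4R)-4-[(tert-butyldimethylsilyl)oxy]cyclopent-2-en-1-one
Product: 3 (4R)-4-methylcyclopent-2-en-1-one, via trans-3-methyl-4-silyloxycyclopentanone 2 (not isolated)
Conditions: MeMgBr (1.3 equiv), CuBr·SMe2 (10 mol %), THF, −40 °C; aq. NH4Cl; then DBU (1.05 equiv), CH2Cl2, 0 °C
Reagents that add atoms: methylmagnesium bromide, C[Mg]Br
Why: Copper-catalysed conjugate addition delivers the methyl group anti to the silyloxy group, which sets the methyl stereocentre, and E1cB loss of silanolate from the β-silyloxy ketone then re-forms the enone on the other side.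

Step 2
Reactants: 3 (4R)-4-methylcyclopent-2-en-1-one
Product: 4 (4R)-2-iodo-4-methylcyclopent-2-en-1-one
Conditions: I2 (1.5 equiv), pyridine/CH2Cl2 (1:1), 0 °C → rt
Reagents that add atoms: iodine, II
Why: Pyridine-mediated α-iodination of the enone (addition–elimination of Baylis–Hillman type) should give the vinyl iodide without touching the stereocentre.

Step 3
Reactants: 4 (4R)-2-iodo-4-methylcyclopent-2-en-1-one; 5 tert-butyl 2-bromopropanoate
Product: 7 tert-butyl 2-[(3R)-3-methyl-5-oxocyclopent-1-en-1-yl]propanoate, via Reformatsky reagent 6 (not isolated)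
Conditions: 5, Zn dust (Me3SiCl-activated), THF, rt; then 4, Pd2(dba)3 (2.5 mol %), XPhos (10 mol %), THF, rt → 45 °C
Reagents that add atoms: none
Why: The zinc enolate formed by insertion should undergo palladium-catalysed Negishi-type cross-coupling with the vinyl iodide faster than carbonyl addition; the new α-stereocentre is left uncontrolled because it is enolised in step 9.

Step 4
Reactants: 7 tert-butyl 2-[(3R)-3-methyl-5-oxocyclopent-1-en-1-yl]propanoate
Product: 8 2-[(3R)-3-methyl-5-oxocyclopent-1-en-1-yl]propanoic acid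
Conditions: CF3CO2H/CH2Cl2 (1:4), 0 °C → rt
Reagents that add atoms: none
Why: Acidolysis of the tert-butyl ester (loss of 2-methylpropene) should free the acid without exposing the base-sensitive γ-stereocentre of the enone to base.

Step 5
Reactants: 9 pent-3-yn-2-one
Product: 10 (2S)-pent-3-yn-2-ol
Conditions: RuCl[(S,S)-TsDPEN](p-cymene) (0.5 mol %), iPrOH, rt
Reagents that add atoms: none
Why: Noyori asymmetric transfer hydrogenation of an alkynyl methyl ketone; the (S,S)-diamine ruthenium hydride distinguishes the alkynyl from the methyl group and should deliver the (S)-carbinol.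

Step 6
Reactants: 10 (2S)-pent-3-yn-2-ol
Product: 12 (2S,3Z)-4-iodopent-3-en-2-ol, via cyclic alkenylalanate 11 (not isolated)
Conditions: NaAlH2(OCH2CH2OMe)2 (Red-Al, 1.5 equiv), THF, 0 °C → rt; then I2 (1.5 equiv), −78 → 0 °C
Reagents that add atoms: iodine, II
Why: Alkoxide-directed trans-hydroalumination places aluminium on the distal alkyne carbon cis to the carbinol, and iodinolysis with retention should give the (Z)-vinyl iodide while the carbinol centre is untouched.

Step 7
Reactants: 12 (2S,3Z)-4-iodopent-3-en-2-ol; 13 [(1E)-buta-1,3-dien-1-yl]benzene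
Product: 14 (2S,3Z,5E,7E)-4-methyl-8-phenylocta-3,5,7-trien-2-ol
Conditions: Pd(OAc)2 (5 mol %), Bu4NCl (1 equiv), K2CO3 (2.5 equiv), DMF, 50 °C
Reagents that add atoms: none
Why: Heck reaction under Jeffery conditions: the alkenylpalladium adds to the terminal carbon of the diene and β-hydride elimination should give the new (E)-alkene, with the (Z)-geometry of the vinyl iodide retained.

Step 8
Reactants: 8 2-[(3R)-3-methyl-5-oxocyclopent-1-en-1-yl]propanoic acid; 14 (2S,3Z,5E,7E)-4-methyl-8-phenylocta-3,5,7-trien-2-ol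
Product: 15 (2S,3Z,5E,7E)-4-methyl-8-phenylocta-3,5,7-trien-2-yl 2-[(3R)-3-methyl-5-oxocyclopent-1-en-1-yl]propanoate
Conditions: EDC·HCl (1.3 equiv), DMAP (0.2 equiv), CH2Cl2, 0 °C → rt
Reagents that add atoms: none
Why: Steglich esterification under near-neutral conditions should avoid ionisation of the trienylic alcohol and leaves its carbinol stereocentre intact.

Step 9
Reactants: 15 (2S,3Z,5E,7E)-4-methyl-8-phenylocta-3,5,7-trien-2-yl 2-[(3R)-3-methyl-5-oxocyclopent-1-en-1-yl]propanoate; 16 isopropenylmagnesium bromide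
Product: 20 (2R,3R,4E)-2,3-dimethyl-2-[(1S,2S,3R)-3-methyl-5-oxo-2-(prop-1-en-2-yl)cyclopentyl]-3-[(1E,3E)-4-phenylbuta-1,3-dien-1-yl]hex-4-enoic acid, via silyl enol ether 17 (not isolated), via bis-silyl ketene acetal 18 (not isolated), via silyl ester 19 (not isolated)
Conditions: 16 (1.3 equiv), CuBr·SMe2 (10 mol %), Me3SiCl (3 equiv), THF, −78 °C; then LiN(iPr)2 (1.6 equiv), Et3N (2 equiv), −78 °C → 65 °C; then 1 M HCl, THF, rt
Reagents that add atoms: none
Why: Copper-catalysed conjugate addition of 16 to the enone, accelerated by Me3SiCl, forms the C3a–C4 bond anti to the C3 methyl group and leaves the ketone as silyl enol ether 17. With the ketone masked, LiN(iPr)2 removes the only remaining acidic proton (α to the ester) and silylation gives ketene acetal 18, in which the cyclic deprotonation model places the bulky ring cis to the allyl oxygen. Warming triggers the Ireland–Claisen rearrangement through a chair transition state with the carbinol methyl equatorial, so the (S)-carbinol and the (Z)-alkene (dienyl axial, anti to the ring) are translated into the C6 and C7 quaternary centres and an (E)-propenyl group; the closest known reaction type is a tandem conjugate addition/enolate Claisen sequence. Acid hydrolysis then frees the acid and the ketone, and C7a, epimerisable α to the ketone, should settle trans to the C3a substituent in the monocyclic ketone. No ring is closed in this step, since ring B is closed by metathesis in step 12. The step needs 1,4-addition to win over copper-mediated allylic substitution of the ester, which −78 °C and Me3SiCl should secure, and a single [3,3] pathway, which is secured because the carbinol carbon carries only one alkenyl group.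

Step 10
Reactants: 20 keto acid from step 9
Product: 21 (2R,3R,4E)-2,3-dimethyl-2-[(1S,4S,5S)-4-methyl-5-(prop-1-en-2-yl)-2-(trifluoromethanesulfonyloxy)cyclopent-2-en-1-yl]-3-[(1E,3E)-4-phenylbuta-1,3-dien-1-yl]hex-4-enoic acid
Conditions: KN(SiMe3)2 (2.3 equiv), THF, −78 °C; then PhNTf2 (1.2 equiv), −78 → 0 °C; 1 M HCl work-up
Reagents that add atoms: N-phenylbis(trifluoromethanesulfonimide), O=S(=O)(N(c1ccccc1)S(=O)(=O)C(F)(F)F)C(F)(F)F
Why: Kinetic deprotonation of the carboxylate ketone should occur at the unhindered C2 methylene and not at the congested C7a methine, and O-triflation fixes this enolate as the vinyl triflate without epimerising C7a.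

Step 11
Reactants: 21 vinyl triflate from step 10
Product: 22 (2R,3R,4E)-2-[(1R,4R,5S)-2-ethyl-4-methyl-5-(prop-1-en-2-yl)cyclopent-2-en-1-yl]-2,3-dimethyl-3-[(1E,3E)-4-phenylbuta-1,3-dien-1-yl]hex-4-enoic acid
Conditions: EtMgBr (3 equiv), Fe(acac)3 (10 mol %), THF/NMP, −30 → 0 °C
Reagents that add atoms: ethylmagnesium bromide, CC[Mg]Br
Why: Iron-catalysed Kumada-type cross-coupling of the alkenyl triflate should install the ethyl group on C1, the first equivalent of Grignard reagent serving only to deprotonate the acid.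

Step 12
Reactants: 22 diene acid from step 11
Product: 23 22-nor-zyggomphic acid B
Conditions: second-generation Hoveyda–Grubbs catalyst RuCl2(=CH-C6H4-2-OiPr)(H2IMes) (10 mol %), toluene (2 mM), 80 °C
Reagents that add atoms: none
Why: Ring-closing metathesis between the isopropenyl and propenyl groups (loss of propene) should close ring B as the trisubstituted C4=C5 alkene, and the trans ring fusion follows from the trans C3a/C7a substituents set in step 9.

Compound list
1 | (4R)-4-[(tert-butyldimethylsilyl)oxy]cyclopent-2-en-1-one | CC(C)(C)[Si](C)(C)O[C@H]1C=CC(=O)C1 | starting material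
2 | (3R,4R)-3-methyl-4-[(tert-butyldimethylsilyl)oxy]cyclopentan-1-one (trans) | C[C@@H]1CC(=O)C[C@H]1O[Si](C)(C)C(C)(C)C | intermediate
3 | (4R)-4-methylcyclopent-2-en-1-one | O=C1C[C@@H](C)C=C1 | intermediate
4 | (4R)-2-iodo-4-methylcyclopent-2-en-1-one | O=C1C[C@@H](C)C=C1I | intermediate
5 | tert-butyl 2-bromopropanoate (racemic) | CC(Br)C(=O)OC(C)(C)C | starting material
6 | bromo(1-tert-butoxy-1-oxopropan-2-yl)zinc (Reformatsky reagent) | CC([Zn]Br)C(=O)OC(C)(C)C | intermediate
7 | tert-butyl 2-[(3R)-3-methyl-5-oxocyclopent-1-en-1-yl]propanoate (both epimers at the propanoate α-carbon) | CC(C(=O)OC(C)(C)C)C1=C[C@H](C)CC1=O | intermediate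
8 | 2-[(3R)-3-methyl-5-oxocyclopent-1-en-1-yl]propanoic acid (both α-epimers) | CC(C(=O)O)C1=C[C@H](C)CC1=O | intermediate
9 | pent-3-yn-2-one | CC#CC(C)=O | starting material
10 | (2S)-pent-3-yn-2-ol | C[C@H](O)C#CC | intermediate
11 | sodium salt of the five-membered cyclic alkoxy(alkenyl)bis(2-methoxyethoxy)aluminate, (S)-carbinol, aluminium cis to the carbinol carbon | C[C@@H]1O[Al-](OCCOC)(OCCOC)C(C)=C1.[Na+] | intermediate
12 | (2S,3Z)-4-iodopent-3-en-2-ol | C[C@H](O)/C=C(\I)C | intermediate
13 | [(1E)-buta-1,3-dien-1-yl]benzene | C=C/C=C/c1ccccc1 | starting material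
14 | (2S,3Z,5E,7E)-4-methyl-8-phenylocta-3,5,7-trien-2-ol | C[C@H](O)/C=C(\C=C\C=C\c1ccccc1)C | intermediate
15 | (2S,3Z,5E,7E)-4-methyl-8-phenylocta-3,5,7-trien-2-yl 2-[(3R)-3-methyl-5-oxocyclopent-1-en-1-yl]propanoate (both α-epimers) | CC(C(=O)O[C@@H](C)/C=C(\C=C\C=C\c1ccccc1)C)C1=C[C@H](C)CC1=O | intermediate
16 | isopropenylmagnesium bromide (prop-1-en-2-ylmagnesium bromide) | CC(=C)[Mg]Br | starting material
17 | trienyl ester 15 after 1,4-addition: 2-[(4R,5R)-4-methyl-5-(prop-1-en-2-yl)-2-(trimethylsilyloxy)cyclopent-1-en-1-yl]propanoate of 14, isopropenyl trans to the ring methyl | C[Si](C)(C)OC1=C(C(C)C(=O)O[C@@H](C)/C=C(\C=C\C=C\c2ccccc2)C)[C@@H](C(C)=C)[C@H](C)C1 | intermediate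
18 | trimethylsilyl ketene acetal of 17, the cyclopentenyl ring cis to the allyl oxygen and the methyl cis to OSiMe3 | C[Si](C)(C)OC1=C(/C(C)=C(/O[Si](C)(C)C)O[C@@H](C)/C=C(\C=C\C=C\c2ccccc2)C)[C@@H](C(C)=C)[C@H](C)C1 | intermediate
19 | trimethylsilyl ester of 20 with the ring ketone as its trimethylsilyl enol ether toward C7a | C[Si](C)(C)OC1=C([C@@](C)(C(=O)O[Si](C)(C)C)[C@](C)(/C=C/C)/C=C/C=C/c2ccccc2)[C@@H](C(C)=C)[C@H](C)C1 | intermediate
20 | (2R,3R,4E)-2,3-dimethyl-2-[(1S,2S,3R)-3-methyl-5-oxo-2-(prop-1-en-2-yl)cyclopentyl]-3-[(1E,3E)-4-phenylbuta-1,3-dien-1-yl]hex-4-enoic acid (all-trans ring) | O=C1C[C@@H](C)[C@H](C(C)=C)[C@H]1[C@@](C)(C(=O)O)[C@](C)(/C=C/C)/C=C/C=C/c1ccccc1 | intermediate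
21 | (2R,3R,4E)-2,3-dimethyl-2-[(1S,4S,5S)-4-methyl-5-(prop-1-en-2-yl)-2-(trifluoromethanesulfonyloxy)cyclopent-2-en-1-yl]-3-[(1E,3E)-4-phenylbuta-1,3-dien-1-yl]hex-4-enoic acid | O=S(=O)(OC1=C[C@@H](C)[C@H](C(C)=C)[C@H]1[C@@](C)(C(=O)O)[C@](C)(/C=C/C)/C=C/C=C/c1ccccc1)C(F)(F)F | intermediate
22 | (2R,3R,4E)-2-[(1R,4R,5S)-2-ethyl-4-methyl-5-(prop-1-en-2-yl)cyclopent-2-en-1-yl]-2,3-dimethyl-3-[(1E,3E)-4-phenylbuta-1,3-dien-1-yl]hex-4-enoic acid | CCC1=C[C@@H](C)[C@H](C(C)=C)[C@H]1[C@@](C)(C(=O)O)[C@](C)(/C=C/C)/C=C/C=C/c1ccccc1 | intermediate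
23 | 22-nor-zyggomphic acid B, (3R,3aS,6S,7R,7aR)-1-ethyl-3,4,6,7-tetramethyl-6-[(1E,3E)-4-phenylbuta-1,3-dien-1-yl]-3a,6,7,7a-tetrahydro-3H-indene-7-carboxylic acid | CCC1=C[C@@H](C)[C@@H]2C(C)=C[C@](C)(/C=C/C=C/c3ccccc3)[C@](C)(C(=O)O)[C@@H]12 | target

Total step count: 12. Longest linear sequence: 9 steps (steps 1–4 and 8–12); steps 5–7 form the second branch.

Steps most likely to fail

1. Step 9. Copper-mediated allylic substitution of the trienyl ester may compete with the 1,4-addition, or enolisation of the crowded ester may be incomplete or poorly selective in geometry, so that the rearrangement stalls or gives the C7 epimer. The fallback reverses the order of the two bond formations and carries the ketone at the alcohol level. Setting out from ester 15, Luche reduction (NaBH4, CeCl3·7H2O, MeOH, −40 °C) should give the allylic alcohol ester F1. Ireland–Claisen rearrangement of this ester alone (KN(SiMe3)2 and Me3SiCl, 3 equiv each, toluene, −78 → 80 °C, the hydroxyl being silylated in the flask; then 1 M HCl) should give the hydroxy acid F2. Oxidation with MnO2 in CH2Cl2 should give the enone acid F3. Copper-catalysed addition of 16 (3 equiv, CuBr·SMe2, Me3SiCl, THF, −78 °C; then 1 M HCl) then comes back to keto acid 20.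

2. Step 12. The ruthenium carbene may engage the conjugated phenylbutadienyl chain and cut it short faster than it loads onto the hindered propenyl group. The fallback masks the diene as a sulfolene. Setting out from 22, liquid SO2 with a trace of hydroquinone in a sealed tube at rt should give the cis-2,5-disubstituted 2,5-dihydrothiophene 1,1-dioxide F4. Ring-closing metathesis under the conditions of step 12 should give the bicyclic sulfolene F5. Cheletropic loss of SO2 (toluene, NaHCO3, 110 °C) regenerates the (E,E)-diene and arrives at 23.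

3. Step 7. Insertion into the diene may be poorly regiocontrolled, or the (Z)-geometry of the vinyl iodide may erode through palladium hydride species. The fallback replaces the Heck reaction by a cross-coupling with a preformed dienyl metal. Hydrostannation of (E)-but-1-en-3-ynylbenzene (Bu3SnH, PdCl2(PPh3)2 cat., THF) should give tributyl[(1E,3E)-4-phenylbuta-1,3-dien-1-yl]stannane F6. Stille coupling of F6 with vinyl iodide 12 (Pd2(dba)3, AsPh3, CuI, DMF, rt) comes back to trienol 14.

Further compounds
F1 | step 9 | (2S,3Z,5E,7E)-4-methyl-8-phenylocta-3,5,7-trien-2-yl 2-[(3R)-5-hydroxy-3-methylcyclopent-1-en-1-yl]propanoate (carbinol and α-carbon epimers) | CC(C(=O)O[C@@H](C)/C=C(\C=C\C=C\c1ccccc1)C)C1=C[C@H](C)CC1O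
F2 | step 9 | (4E)-2-[(3R)-5-hydroxy-3-methylcyclopent-1-en-1-yl]-2,3-dimethyl-3-[(1E,3E)-4-phenylbuta-1,3-dien-1-yl]hex-4-enoic acid, quaternary centres as in 20 | OC1C[C@@H](C)C=C1[C@@](C)(C(=O)O)[C@](C)(/C=C/C)/C=C/C=C/c1ccccc1
F3 | step 9 | (4E)-2,3-dimethyl-2-[(3R)-3-methyl-5-oxocyclopent-1-en-1-yl]-3-[(1E,3E)-4-phenylbuta-1,3-dien-1-yl]hex-4-enoic acid, quaternary centres as in 20 | O=C1C[C@@H](C)C=C1[C@@](C)(C(=O)O)[C@](C)(/C=C/C)/C=C/C=C/c1ccccc1
F4 | step 12 | acid 22 with the phenylbutadienyl group masked as a cis-5-phenyl-2,5-dihydrothiophen-2-yl 1,1-dioxide (both cis diastereomers) | CCC1=C[C@@H](C)[C@H](C(C)=C)[C@H]1[C@@](C)(C(=O)O)[C@](C)(/C=C/C)C1C=CC(c2ccccc2)S1(=O)=O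
F5 | step 12 | acid 23 with the phenylbutadienyl group masked as a cis-5-phenyl-2,5-dihydrothiophen-2-yl 1,1-dioxide | CCC1=C[C@@H](C)[C@@H]2C(C)=C[C@](C)(C3C=CC(c4ccccc4)S3(=O)=O)[C@](C)(C(=O)O)[C@@H]12
F6 | step 7 | tributyl[(1E,3E)-4-phenylbuta-1,3-dien-1-yl]stannane | CCCC[Sn](CCCC)(CCCC)/C=C/C=C/c1ccccc1
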